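**Strategy.** Ring B of the perhydro-1-benzoxepine (C5a, C6, C7, C8, C9, C9a) is closed last by a biomimetic epoxonium/allylsilane cyclization. In precursor 27, which already carries the cis-decalin (rings C and D), a silyl triflate makes the internal epoxide oxygen attack the terminal epoxide (ring A, O1–C2). The resulting epoxonium is opened at C5a by the allylsilane carbon C6. The step exploits the trans A/B fusion, in which O1 on C9a lies anti to the new C5a–C6 bond, and the oxygenated C7 next to C6. One operation sets C5a and C6, transfers C3 and C9a from two Shi epoxidations and leaves a C7 methylidene for hydration.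

Key step: step 16

Remark on the chemistry: the L-fructose-derived enantiomer of the Shi ketone is assumed to be available (commercial, or from L-sorbose); it is a catalyst and contributes no atoms. Atom labels: 1-benzoxepine numbering for rings A/B, naphthalene numbering for rings C/D.

**Step 1**
Reactants: 1 (S)-(+)-carvone
Product: 2 (5S)-5-(3-chloroprop-1-en-2-yl)-2-methylcyclohex-2-en-1-one
Conditions: Ca(OCl)2, solid CO2, CH2Cl2/H2O, 0 °C
Reagents that add atoms: calcium hypochlorite, [Ca+2].[O-]Cl.[O-]Cl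
Why: Ene-type allylic chlorination by HOCl attacks the electron-rich 1,1-disubstituted alkene and not the enone, giving the 2-substituted allyl chloride with shift of the double bond; C5 is untouched.

**Step 2**
Reactants: 2 (5S)-5-(3-chloroprop-1-en-2-yl)-2-methylcyclohex-2-en-1-one; 3 pentane-2,4-dione
Product: 5 (5S)-2-methyl-5-(5-oxohex-1-en-2-yl)cyclohex-2-en-1-one, via C-alkylated pentanedione 4 (not isolated)
Conditions: K2CO3, NaI (cat.), EtOH, reflux
Reagents that add atoms: none
Why: SN2 C-alkylation of the acetylacetone anion by the allylic chloride followed by in situ retro-Claisen deacetylation gives the methyl ketone without a strong base, so the enone is not enolised.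

**Step 3**
Reactants: 5 (5S)-2-methyl-5-(5-oxohex-1-en-2-yl)cyclohex-2-en-1-one
Product: 6 (5S)-5-(5-hydroxy-5-methylhex-1-en-2-yl)-2-methylcyclohex-2-en-1-one
Conditions: MeMgBr (1.1 equiv), THF, −78 °C; aq. NH4Cl
Reagents that add atoms: methylmagnesium bromide, C[Mg]Br
Why: Chemoselective Grignard 1,2-addition, since the unhindered saturated methyl ketone should react at −78 °C much faster than the conjugated α-methyl enone carbonyl.

**Step 4**
Reactants: 6 (5S)-5-(5-hydroxy-5-methylhex-1-en-2-yl)-2-methylcyclohex-2-en-1-one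
Product: 7 bis(trimethylsilyl) derivative of 6 (cross-conjugated trimethylsilyl dienol ether with C1=C6 and C2=C3, tertiary O-trimethylsilyl ether, 5S)
Conditions: LiN(i-Pr)2 (2.3 equiv), Me3SiCl (3 equiv, in situ), THF, −78 °C
Reagents that add atoms: chlorotrimethylsilane, C[Si](C)(C)Cl
Why: Kinetic deprotonation at the α′-CH2 of the enone with in situ silylation gives the cross-conjugated silyl dienol ether (and silylates the tertiary alkoxide), fixing C6 as the nucleophilic carbon for ring closure.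

**Step 5**
Reactants: 7 bis(trimethylsilyl) derivative of 6
Product: 8 (4aS,8aR)-2,8,8-trimethyl-5-methylidene-4a,5,6,7,8,8a-hexahydronaphthalen-1(4H)-one (cis-fused)
Conditions: TiCl4 (1.1 equiv), 2,6-di-tert-butyl-4-methylpyridine (0.2 equiv), CH2Cl2, −78 °C
Reagents that add atoms: none
Why: Intramolecular Lewis-acid-mediated α-tert-alkylation of a silyl enol ether (SN1, Mukaiyama type): the tertiary cation is attacked by the dienol ether carbon through a six-membered transition state in which the tether is delivered from the face of its own attachment, so C8a should form cis to H-4a.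

**Step 6**
Reactants: 8 (4aS,8aR)-2,8,8-trimethyl-5-methylidene-4a,5,6,7,8,8a-hexahydronaphthalen-1(4H)-one; 9 methyl phenyl sulfone
Product: 11 (1S,4aS,8aR)-2,8,8-trimethyl-5-methylidene-1-[(phenylsulfonyl)methyl]-1,4,4a,5,6,7,8,8a-octahydronaphthalen-1-ol, via lithiated sulfone 10 (not isolated)
Conditions: n-BuLi, THF, −78 °C; CeCl3; then 8, −78 °C; aq. NH4Cl
Reagents that add atoms: none
Why: 1,2-Addition of the α-sulfonyl carbanion as its organocerium reagent, which suppresses enolisation and thus epimerisation of C8a, anti to the adjacent quaternary carbon; the new carbinol centre (1S expected) is removed in step 7.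

**Step 7**
Reactants: 11 (1S,4aS,8aR)-2,8,8-trimethyl-5-methylidene-1-[(phenylsulfonyl)methyl]-1,4,4a,5,6,7,8,8a-octahydronaphthalen-1-ol
Product: 12 (4aR,8aS)-3,5,5-trimethyl-8-methylidene-4-[(phenylsulfonyl)methyl]-4a,5,6,7,8,8a-hexahydronaphthalen-2(1H)-one
Conditions: pyridinium chlorochromate (C5H5NH[CrO3Cl]), 4 Å molecular sieves, CH2Cl2, rt
Reagents that add atoms: pyridinium chlorochromate, [O-][Cr](=O)(=O)Cl.c1cc[nH+]cc1
Why: Babler–Dauben oxidative 1,3-transposition, in which the chromate ester of the tertiary allylic alcohol undergoes a [3,3] shift and oxidation to the transposed tetrasubstituted enone.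

**Step 8**
Reactants: 13 ethyl acetoacetate; 14 geranyl bromide ((2E)-1-bromo-3,7-dimethylocta-2,6-diene)
Product: 16 ethyl (6E)-7,11-dimethyl-3-oxododeca-6,10-dienoate, via acetoacetate dianion 15 (not isolated)
Conditions: NaH, THF, 0 °C; n-BuLi, 0 °C; then 14, 0 °C
Reagents that add atoms: none
Why: Alkylation of the acetoacetate dianion at its terminal carbon by the allylic bromide (SN2) with retention of the E alkene.

**Step 9**
Reactants: 16 ethyl (6E)-7,11-dimethyl-3-oxododeca-6,10-dienoate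
Product: 18 ethyl (2Z,6E)-3-[(diethoxyphosphoryl)oxy]-7,11-dimethyldodeca-2,6,10-trienoate, via sodium enolate 17 (not isolated)
Conditions: NaH, Et2O, 0 °C; ClP(O)(OEt)2
Reagents that add atoms: diethyl chlorophosphate, CCOP(=O)(Cl)OCC
Why: O-Phosphorylation of the chelated sodium Z-enolate in ether should give the (Z)-enol phosphate stereoselectively.

**Step 10**
Reactants: 18 ethyl (2Z,6E)-3-[(diethoxyphosphoryl)oxy]-7,11-dimethyldodeca-2,6,10-trienoate
Product: 19 ethyl (2Z,6E)-7,11-dimethyl-3-[(trimethylsilyl)methyl]dodeca-2,6,10-trienoate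
Conditions: Me3SiCH2MgCl, Ni(acac)2 (5 mol %), THF, 0 °C to rt
Reagents that add atoms: (trimethylsilyl)methylmagnesium chloride, C[Si](C)(C)C[Mg]Cl
Why: Nickel-catalysed Kumada-type coupling of the enol phosphate proceeds with retention of alkene geometry, giving the allylsilane with the silylmethyl group cis to the ester; conjugation deactivates this alkene for step 11.

**Step 11**
Reactants: 19 ethyl (2Z,6E)-7,11-dimethyl-3-[(trimethylsilyl)methyl]dodeca-2,6,10-trienoate
Product: 20 ethyl (2Z)-5-[(2S,3S)-3-{2-[(2S)-3,3-dimethyloxiran-2-yl]ethyl}-3-methyloxiran-2-yl]-3-[(trimethylsilyl)methyl]pent-2-enoate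
Conditions: L-fructose-derived Shi ketone (0.6 equiv), Oxone (2KHSO5·KHSO4·K2SO4), K2CO3, Bu4NHSO4, MeCN/CH2(OMe)2/aq. Na2B4O7 buffer, 0 °C
Reagents that add atoms: potassium peroxymonosulfate, [K+].[O-]S(=O)(=O)OO
Why: Shi asymmetric epoxidation (chiral dioxirane) of the two electron-rich trisubstituted alkenes, each on the face dictated by the ketone, should give the three (S)-configured epoxide carbons; the ester-conjugated alkene is inert.

**Step 12**
Reactants: 20 ethyl (2Z)-5-[(2S,3S)-3-{2-[(2S)-3,3-dimethyloxiran-2-yl]ethyl}-3-methyloxiran-2-yl]-3-[(trimethylsilyl)methyl]pent-2-enoate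
Product: 21 (2Z)-5-[(2S,3S)-3-{2-[(2S)-3,3-dimethyloxiran-2-yl]ethyl}-3-methyloxiran-2-yl]-3-[(trimethylsilyl)methyl]pent-2-en-1-ol
Conditions: i-Bu2AlH (2.5 equiv), CH2Cl2, −78 °C; Rochelle salt
Reagents that add atoms: none
Why: 1,2-Reduction of the unsaturated ester by the aluminium hydride at −78 °C leaves the trisubstituted epoxides and the allylsilane intact.

**Step 13**
Reactants: 21 (2Z)-5-[(2S,3S)-3-{2-[(2S)-3,3-dimethyloxiran-2-yl]ethyl}-3-methyloxiran-2-yl]-3-[(trimethylsilyl)methyl]pent-2-en-1-ol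
Product: 23 (2S,3S)-3-[(3Z)-5-bromo-3-[(trimethylsilyl)methyl]pent-3-en-1-yl]-2-{2-[(2S)-3,3-dimethyloxiran-2-yl]ethyl}-2-methyloxirane, via allylic mesylate 22 (not isolated)
Conditions: MeSO2Cl, Et3N, THF, −40 °C; then LiBr, THF, 0 °C
Reagents that add atoms: lithium bromide, [Li+].[Br-]; methanesulfonyl chloride, CS(=O)(=O)Cl (in 22 only)
Why: Mesylation and SN2 displacement by bromide (Finkelstein type) under non-acidic conditions give the primary allylic bromide without transposition.

**Step 14**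
Reactants: 12 (4aR,8aS)-3,5,5-trimethyl-8-methylidene-4-[(phenylsulfonyl)methyl]-4a,5,6,7,8,8a-hexahydronaphthalen-2(1H)-one; 23 allylic bromide
Product: 25 (4aR,8aS)-4-{(3Z)-6-[(2S,3S)-3-{2-[(2S)-3,3-dimethyloxiran-2-yl]ethyl}-3-methyloxiran-2-yl]-1-(phenylsulfonyl)-4-[(trimethylsilyl)methyl]hex-3-en-1-yl}-3,5,5-trimethyl-8-methylidene-4a,5,6,7,8,8a-hexahydronaphthalen-2(1H)-one (epimers at the sulfonyl carbon), via sulfonyl carbanion potassium salt 24 (not isolated)
Conditions: KN(SiMe3)2 (1.05 equiv), THF, −78 °C; then 23, −78 to −20 °C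
Reagents that add atoms: none
Why: SN2 alkylation of the doubly stabilised (α-sulfonyl, vinylogous ketone) carbanion at the sulfonyl-bearing carbon by the primary allylic bromide; attack through the ring α-carbon would create a quaternary centre and is disfavoured; the new centre is removed in step 15.

**Step 15**
Reactants: 25 coupled sulfone
Product: 27 (4aR,8aS)-4-{(3Z)-6-[(2S,3S)-3-{2-[(2S)-3,3-dimethyloxiran-2-yl]ethyl}-3-methyloxiran-2-yl]-4-[(trimethylsilyl)methyl]hex-3-en-1-yl}-3,5,5-trimethyl-8-methylidene-4a,5,6,7,8,8a-hexahydronaphthalen-2(1H)-one, via deconjugated ketone 26 (not isolated)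
Conditions: SmI2 (3 equiv), THF/MeOH, −78 °C; then DBU (cat.), CH2Cl2, rt
Reagents that add atoms: none
Why: SmI2 reduces the enone to its radical anion, which expels the γ-sulfinate (vinylogous reductive desulfonylation of an α-sulfonyl ketone) to a dienolate, and DBU returns the kinetically protonated β,γ-isomer to the conjugated tetrasubstituted enone.

**Step 16**
Reactants: 27 diepoxy allylsilane enone
Product: 29 (4aR,8aS)-3,5,5-trimethyl-8-methylidene-4-{2-[(3S,5aS,6R,9aS)-2,2,5a-trimethyl-7-methylidene-3-(triethylsilyloxy)decahydro-1-benzoxepin-6-yl]ethyl}-4a,5,6,7,8,8a-hexahydronaphthalen-2(1H)-one, via epoxonium triflate 28 (not isolated)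
Conditions: Et3SiOSO2CF3 (1.5 equiv), 2,6-di-tert-butyl-4-methylpyridine (2 equiv), CH2Cl2, −78 °C
Reagents that add atoms: triethylsilyl trifluoromethanesulfonate, CC[Si](CC)(CC)OS(=O)(=O)C(F)(F)F
Why: The silyl triflate activates the terminal dimethyl-substituted epoxide, whose tertiary carbon C2 is attacked by the oxygen of the neighbouring epoxide to give the bridged epoxonium ion 28 (ring A is closed first, through O1–C2), and the allylsilane carbon C6 then opens 28 at the tertiary carbon C5a with loss of the silyl group, so that ring B is closed last and a C7 methylidene results. The closest known reaction type is the Lewis-acid-promoted tandem oxa-/carbacyclization of 1,5-diepoxides terminated by enol silanes or propargylsilanes, combined with the allylsilane-terminated epoxide–olefin cyclization. Ring A forms by endo-selective epoxide opening at the more substituted carbon (7-endo overall once the C5a–O bond is cleaved); ring B forms by 6-endo-trig attack of the alkene on C5a (exo with respect to the breaking C5a–O bond) through a chair transition state. C5a is set by inversion at the epoxide carbon, C6 by the alkene geometry (linker carbon trans to C8), which places H-6 axial and the ethylene linker equatorial; C3 and C9a are carried over unchanged from the (S)-configured epoxides. The step needs activation of the terminal rather than the internal epoxide and attack at C5a rather than C9a; both follow from the higher substitution of the attacked carbons and the absence of protic acid, while the enone and the 1,1-disubstituted alkene of ring D should be inert at −78 °C.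

**Step 17**
Reactants: 29 cyclized bis(methylidene) enone
Product: 30 (4aR,8S,8aS)-8-hydroxy-4-{2-[(3S,5aS,6S,7S,9aS)-7-hydroxy-2,2,5a,7-tetramethyl-3-(triethylsilyloxy)decahydro-1-benzoxepin-6-yl]ethyl}-3,5,5,8-tetramethyl-4a,5,6,7,8,8a-hexahydronaphthalen-2(1H)-one
Conditions: Co(acac)2 (20 mol %), PhSiH3, O2 (1 atm), i-PrOH/CH2Cl2, rt
Reagents that add atoms: dioxygen, O=O
Why: Mukaiyama hydration (hydrogen-atom transfer, O2 trapping, reduction) converts both 1,1-disubstituted alkenes into tertiary alcohols; O2 should approach the ring-B radical equatorially, anti to the axial C5a methyl, and the ring-D radical from the convex face of the cis-decalin (OH cis to the ring-fusion hydrogens), while the tetrasubstituted enone does not accept a hydrogen atom.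

**Step 18**
Reactants: 30 enone diol
Product: 31 (1S,4aR,7S,8aS)-5-{2-[(3S,5aS,6S,7S,9aS)-7-hydroxy-2,2,5a,7-tetramethyl-3-(triethylsilyloxy)decahydro-1-benzoxepin-6-yl]ethyl}-1,4,4,6-tetramethyl-1,2,3,4,4a,7,8,8a-octahydronaphthalene-1,7-diol
Conditions: (R)-2-methyl-CBS-oxazaborolidine (0.5 equiv), BH3·SMe2, THF, −30 °C
Reagents that add atoms: none
Why: Corey–Bakshi–Shibata reduction: with the alkenyl arm as the large group, the (R)-oxazaborolidine should deliver hydride to the face cis to the ring-D carbons and give the (7S)-allylic alcohol under reagent control.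

**Step 19**
Reactants: 31 (7S)-allylic alcohol
Product: 33 (1S,4aR,7R,8aS)-7-hydroperoxy-5-{2-[(3S,5aS,6S,7S,9aS)-7-hydroxy-2,2,5a,7-tetramethyl-3-(triethylsilyloxy)decahydro-1-benzoxepin-6-yl]ethyl}-1,4,4,6-tetramethyl-1,2,3,4,4a,7,8,8a-octahydronaphthalen-1-ol, via allylic mesylate 32 (not isolated)
Conditions: MeSO2Cl, Et3N, CH2Cl2, −65 °C; then anhydrous H2O2 in Et2O, −110 to −40 °C
Reagents that add atoms: hydrogen peroxide, OO; methanesulfonyl chloride, CS(=O)(=O)Cl (in 32 only)
Why: SN2 displacement of the secondary allylic mesylate by H2O2 with inversion (hydroperoxide synthesis from sulfonates) should convert the (7S)-mesylate into the (7R)-hydroperoxide; the tertiary alcohols are not sulfonylated at −65 °C and SN2′ attack at the fully substituted C5 is blocked.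

**Step 20**
Reactants: 33 silyl-protected hydroperoxide
Product: 34 (1S,4aR,7R,8aS)-5-{2-[(3S,5aS,6S,7S,9aS)-3,7-dihydroxy-2,2,5a,7-tetramethyldecahydro-1-benzoxepin-6-yl]ethyl}-7-hydroperoxy-1,4,4,6-tetramethyl-1,2,3,4,4a,7,8,8a-octahydronaphthalen-1-ol
Conditions: HF·pyridine, pyridine/THF, 0 °C
Reagents that add atoms: none
Why: Fluoride cleavage of the triethylsilyl ether under mildly acidic conditions that an allylic hydroperoxide should tolerate.

**Compound list**

1 | (S)-(+)-carvone | CC1=CC[C@@H](CC1=O)C(C)=C | starting material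
2 | (5S)-5-(3-chloroprop-1-en-2-yl)-2-methylcyclohex-2-en-1-one | CC1=CC[C@@H](CC1=O)C(=C)CCl | intermediate
3 | pentane-2,4-dione | CC(=O)CC(C)=O | starting material
4 | 3-{2-[(1S)-4-methyl-5-oxocyclohex-3-en-1-yl]prop-2-en-1-yl}pentane-2,4-dione (not isolated) | CC1=CC[C@@H](CC1=O)C(=C)CC(C(C)=O)C(C)=O | intermediate
5 | (5S)-2-methyl-5-(5-oxohex-1-en-2-yl)cyclohex-2-en-1-one | CC1=CC[C@@H](CC1=O)C(=C)CCC(C)=O | intermediate
6 | (5S)-5-(5-hydroxy-5-methylhex-1-en-2-yl)-2-methylcyclohex-2-en-1-one | CC1=CC[C@@H](CC1=O)C(=C)CCC(C)(C)O | intermediate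
7 | bis(trimethylsilyl) derivative of 6 (dienol ether and tertiary silyl ether, 5S) | CC1=CC[C@@H](C=C1O[Si](C)(C)C)C(=C)CCC(C)(C)O[Si](C)(C)C | intermediate
8 | (4aS,8aR)-2,8,8-trimethyl-5-methylidene-4a,5,6,7,8,8a-hexahydronaphthalen-1(4H)-one | O=C1C(C)=CC[C@H]2[C@@H]1C(C)(C)CCC2=C | intermediate
9 | methyl phenyl sulfone | CS(=O)(=O)c1ccccc1 | starting material
10 | [(phenylsulfonyl)methyl]lithium (not isolated) | [Li]CS(=O)(=O)c1ccccc1 | intermediate
11 | (1S,4aS,8aR)-2,8,8-trimethyl-5-methylidene-1-[(phenylsulfonyl)methyl]-1,4,4a,5,6,7,8,8a-octahydronaphthalen-1-ol | O[C@]1(CS(=O)(=O)c2ccccc2)C(C)=CC[C@H]3[C@@H]1C(C)(C)CCC3=C | intermediate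
12 | (4aR,8aS)-3,5,5-trimethyl-8-methylidene-4-[(phenylsulfonyl)methyl]-4a,5,6,7,8,8a-hexahydronaphthalen-2(1H)-one | CC1=C(CS(=O)(=O)c3ccccc3)[C@@H]2[C@H](CC1=O)C(=C)CCC2(C)C | intermediate
13 | ethyl acetoacetate | CCOC(=O)CC(C)=O | starting material
14 | geranyl bromide | CC(C)=CCC/C(C)=C/CBr | starting material
15 | sodium lithium dianion of ethyl acetoacetate (not isolated) | CCOC(=O)C=C(C[Li])O[Na] | intermediate
16 | ethyl (6E)-7,11-dimethyl-3-oxododeca-6,10-dienoate | CCOC(=O)CC(=O)CC/C=C(\C)CCC=C(C)C | intermediate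
17 | sodium (Z)-enolate of 16 (not isolated) | CCOC(=O)/C=C(\O[Na])CC/C=C(\C)CCC=C(C)C | intermediate
18 | ethyl (2Z,6E)-3-[(diethoxyphosphoryl)oxy]-7,11-dimethyldodeca-2,6,10-trienoate | CCOC(=O)/C=C(\OP(=O)(OCC)OCC)CC/C=C(\C)CCC=C(C)C | intermediate
19 | ethyl (2Z,6E)-7,11-dimethyl-3-[(trimethylsilyl)methyl]dodeca-2,6,10-trienoate | CCOC(=O)/C=C(\C[Si](C)(C)C)CC/C=C(\C)CCC=C(C)C | intermediate
20 | ethyl (2Z)-5-[(2S,3S)-3-{2-[(2S)-3,3-dimethyloxiran-2-yl]ethyl}-3-methyloxiran-2-yl]-3-[(trimethylsilyl)methyl]pent-2-enoate | CCOC(=O)/C=C(\C[Si](C)(C)C)CC[C@@H]1O[C@@]1(C)CC[C@@H]1OC1(C)C | intermediate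
21 | (2Z)-5-[(2S,3S)-3-{2-[(2S)-3,3-dimethyloxiran-2-yl]ethyl}-3-methyloxiran-2-yl]-3-[(trimethylsilyl)methyl]pent-2-en-1-ol | OC/C=C(\C[Si](C)(C)C)CC[C@@H]1O[C@@]1(C)CC[C@@H]1OC1(C)C | intermediate
22 | methanesulfonate of 21 (not isolated) | CS(=O)(=O)OC/C=C(\C[Si](C)(C)C)CC[C@@H]1O[C@@]1(C)CC[C@@H]1OC1(C)C | intermediate
23 | allylic bromide corresponding to 21 (Z, all epoxide carbons S) | BrC/C=C(\C[Si](C)(C)C)CC[C@@H]1O[C@@]1(C)CC[C@@H]1OC1(C)C | intermediate
24 | potassium salt of the sulfonyl carbanion of 12 (not isolated) | [K+].CC1=C([CH-]S(=O)(=O)c3ccccc3)[C@@H]2[C@H](CC1=O)C(=C)CCC2(C)C | intermediate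
25 | coupled sulfone (4aR,8aS; chain 3Z; epoxides S,S and S; epimers at the sulfonyl carbon) | CC1=C(C(C/C=C(\C[Si](C)(C)C)CC[C@@H]3O[C@@]3(C)CC[C@@H]3OC3(C)C)S(=O)(=O)c3ccccc3)[C@@H]2[C@H](CC1=O)C(=C)CCC2(C)C | intermediate
26 | β,γ-unsaturated (exocyclic alkylidene) isomer of 27 (not isolated; new centre and alkene geometry undefined) | CC1C(=CC/C=C(\C[Si](C)(C)C)CC[C@@H]3O[C@@]3(C)CC[C@@H]3OC3(C)C)[C@@H]2[C@H](CC1=O)C(=C)CCC2(C)C | intermediate
27 | (4aR,8aS)-4-{(3Z)-6-[(2S,3S)-3-{2-[(2S)-3,3-dimethyloxiran-2-yl]ethyl}-3-methyloxiran-2-yl]-4-[(trimethylsilyl)methyl]hex-3-en-1-yl}-3,5,5-trimethyl-8-methylidene-4a,5,6,7,8,8a-hexahydronaphthalen-2(1H)-one | CC1=C(CC/C=C(\C[Si](C)(C)C)CC[C@@H]3O[C@@]3(C)CC[C@@H]3OC3(C)C)[C@@H]2[C@H](CC1=O)C(=C)CCC2(C)C | intermediate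
28 | bridged epoxonium triflate (O1 bonded to C2, C5a and C9a; C3–O–SiEt3) (not isolated) | CC1=C(CC/C=C(\C[Si](C)(C)C)CC[C@@H]3[O+]4[C@@]3(C)CC[C@H](O[Si](CC)(CC)CC)C4(C)C)[C@@H]2[C@H](CC1=O)C(=C)CCC2(C)C.[O-]S(=O)(=O)C(F)(F)F | intermediate
29 | (4aR,8aS)-3,5,5-trimethyl-8-methylidene-4-{2-[(3S,5aS,6R,9aS)-2,2,5a-trimethyl-7-methylidene-3-(triethylsilyloxy)decahydro-1-benzoxepin-6-yl]ethyl}-4a,5,6,7,8,8a-hexahydronaphthalen-2(1H)-one | CC1=C(CC[C@H]2[C@]3(C)CC[C@H](O[Si](CC)(CC)CC)C(C)(C)O[C@H]3CCC2=C)[C@@H]2[C@H](CC1=O)C(=C)CCC2(C)C | intermediate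
30 | (4aR,8S,8aS)-8-hydroxy-4-{2-[(3S,5aS,6S,7S,9aS)-7-hydroxy-2,2,5a,7-tetramethyl-3-(triethylsilyloxy)decahydro-1-benzoxepin-6-yl]ethyl}-3,5,5,8-tetramethyl-4a,5,6,7,8,8a-hexahydronaphthalen-2(1H)-one | CC1=C(CC[C@H]2[C@]3(C)CC[C@H](O[Si](CC)(CC)CC)C(C)(C)O[C@H]3CC[C@]2(C)O)[C@@H]2[C@H](CC1=O)[C@@](C)(O)CCC2(C)C | intermediate
31 | (1S,4aR,7S,8aS)-5-{2-[(3S,5aS,6S,7S,9aS)-7-hydroxy-2,2,5a,7-tetramethyl-3-(triethylsilyloxy)decahydro-1-benzoxepin-6-yl]ethyl}-1,4,4,6-tetramethyl-1,2,3,4,4a,7,8,8a-octahydronaphthalene-1,7-diol | CC1=C(CC[C@H]2[C@]3(C)CC[C@H](O[Si](CC)(CC)CC)C(C)(C)O[C@H]3CC[C@]2(C)O)[C@@H]2[C@H](C[C@@H]1O)[C@@](C)(O)CCC2(C)C | intermediate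
32 | 7-O-methanesulfonate of 31 (7S) (not isolated) | CC1=C(CC[C@H]2[C@]3(C)CC[C@H](O[Si](CC)(CC)CC)C(C)(C)O[C@H]3CC[C@]2(C)O)[C@@H]2[C@H](C[C@@H]1OS(C)(=O)=O)[C@@](C)(O)CCC2(C)C | intermediate
33 | 3-O-triethylsilyl ether of the target (7R-hydroperoxide) | CC1=C(CC[C@H]2[C@]3(C)CC[C@H](O[Si](CC)(CC)CC)C(C)(C)O[C@H]3CC[C@]2(C)O)[C@@H]2[C@H](C[C@H]1OO)[C@@](C)(O)CCC2(C)C | intermediate
34 | (1S,4aR,7R,8aS)-5-{2-[(3S,5aS,6S,7S,9aS)-3,7-dihydroxy-2,2,5a,7-tetramethyldecahydro-1-benzoxepin-6-yl]ethyl}-7-hydroperoxy-1,4,4,6-tetramethyl-1,2,3,4,4a,7,8,8a-octahydronaphthalen-1-ol | CC1=C(CC[C@H]2[C@]3(C)CC[C@H](O)C(C)(C)O[C@H]3CC[C@]2(C)O)[C@@H]2[C@H](C[C@H]1OO)[C@@](C)(O)CCC2(C)C | target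

**Totals.** 20 steps; longest linear sequence 14 steps (steps 1–7, then 14–20).

**Steps most likely to fail**

Step 16. The cascade may lose its order of events: the allylsilane or triflate may open the internal epoxide directly, the allylsilane may be protodesilylated, or the epoxonium may open at C9a to a tetrahydropyran, all on a late convergent intermediate. The fallback closes ring B on the small left fragment before the fragments are joined; decalin 12 is already in hand, so ring B is still the last ring formed. It sets out from 21, which is acetylated (Ac2O, pyridine) to the allylic acetate F1. Et3SiOSO2CF3 and 2,6-di-tert-butyl-4-methylpyridine at −78 °C then effect the same epoxonium/allylsilane cyclization on this simple substrate to give the bicyclic acetate F2. K2CO3/MeOH liberates the primary alcohol F3, and I2, PPh3 and imidazole give the iodide F4. Carbanion 24 (from 12) is alkylated with F4 in THF/DMPU to the sulfone F5, and SmI2 then DBU, as in step 15, return to 29.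

Step 19. The secondary allylic mesylate may ionise to the tertiary-allylic cation with loss of configuration, eliminate to the diene, or the hydroperoxide may decompose under base. The fallback sets out from 30. NaBH4/CeCl3 (Luche reduction, axial hydride delivery) gives the (7R)-allylic alcohol F6. CBr4/PPh3 (Appel reaction, inversion) gives the pseudoaxial (7S)-bromide F7. Displacement with 2-methoxyprop-2-yl hydroperoxide and CsOH in DMF (SN2 by a protected, weakly basic peroxide nucleophile, inversion) gives the (7R)-perketal F8. Brief treatment with AcOH/THF/H2O removes the ketal and returns to 33.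

Step 17. Oxygen trapping of one of the two tertiary radicals may show poor facial selectivity, or reduction may compete with oxygenation. The fallback sets out from 29. m-CPBA/NaHCO3 epoxidises both exocyclic alkenes from their open faces (equatorial attack at C7 of ring B, convex face of ring D) to the bis-epoxide F9. LiBHEt3 opens both epoxides at their CH2 termini and also reduces the enone carbonyl, giving the triol F10 as a mixture of epimers at the allylic carbinol. MnO2 reoxidises the allylic alcohol and returns to 30.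

**Further compounds**

F1 | step 16 | (2Z)-5-[(2S,3S)-3-{2-[(2S)-3,3-dimethyloxiran-2-yl]ethyl}-3-methyloxiran-2-yl]-3-[(trimethylsilyl)methyl]pent-2-en-1-yl acetate | CC(=O)OC/C=C(\C[Si](C)(C)C)CC[C@@H]1O[C@@]1(C)CC[C@@H]1OC1(C)C
F2 | step 16 | [(3S,5aS,6R,9aS)-2,2,5a-trimethyl-7-methylidene-3-(triethylsilyloxy)decahydro-1-benzoxepin-6-yl]methyl acetate | CC(=O)OC[C@H]1[C@]2(C)CC[C@H](O[Si](CC)(CC)CC)C(C)(C)O[C@H]2CCC1=C
F3 | step 16 | [(3S,5aS,6R,9aS)-2,2,5a-trimethyl-7-methylidene-3-(triethylsilyloxy)decahydro-1-benzoxepin-6-yl]methanol | OC[C@H]1[C@]2(C)CC[C@H](O[Si](CC)(CC)CC)C(C)(C)O[C@H]2CCC1=C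
F4 | step 16 | (3S,5aS,6R,9aS)-6-(iodomethyl)-2,2,5a-trimethyl-7-methylidene-3-(triethylsilyloxy)decahydro-1-benzoxepine | IC[C@H]1[C@]2(C)CC[C@H](O[Si](CC)(CC)CC)C(C)(C)O[C@H]2CCC1=C
F5 | step 16 | (4aR,8aS)-3,5,5-trimethyl-8-methylidene-4-{1-(phenylsulfonyl)-2-[(3S,5aS,6R,9aS)-2,2,5a-trimethyl-7-methylidene-3-(triethylsilyloxy)decahydro-1-benzoxepin-6-yl]ethyl}-4a,5,6,7,8,8a-hexahydronaphthalen-2(1H)-one (epimers at the sulfonyl carbon) | CC1=C(C(C[C@H]3[C@]4(C)CC[C@H](O[Si](CC)(CC)CC)C(C)(C)O[C@H]4CCC3=C)S(=O)(=O)c3ccccc3)[C@@H]2[C@H](CC1=O)C(=C)CCC2(C)C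
F6 | step 19 | (7R)-epimer of 31 | CC1=C(CC[C@H]2[C@]3(C)CC[C@H](O[Si](CC)(CC)CC)C(C)(C)O[C@H]3CC[C@]2(C)O)[C@@H]2[C@H](C[C@H]1O)[C@@](C)(O)CCC2(C)C
F7 | step 19 | (7S)-7-bromo analogue of 31 (Br in place of the allylic OH) | CC1=C(CC[C@H]2[C@]3(C)CC[C@H](O[Si](CC)(CC)CC)C(C)(C)O[C@H]3CC[C@]2(C)O)[C@@H]2[C@H](C[C@@H]1Br)[C@@](C)(O)CCC2(C)C
F8 | step 19 | (7R)-7-[(2-methoxypropan-2-yl)peroxy] analogue of 33 | CC1=C(CC[C@H]2[C@]3(C)CC[C@H](O[Si](CC)(CC)CC)C(C)(C)O[C@H]3CC[C@]2(C)O)[C@@H]2[C@H](C[C@H]1OOC(C)(C)OC)[C@@](C)(O)CCC2(C)C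
F9 | step 17 | bis(spiro-epoxide) of 29 (oxirane oxygens equatorial at C7 of ring B and on the convex face of ring D) | CC1=C(CC[C@H]2[C@]3(C)CC[C@H](O[Si](CC)(CC)CC)C(C)(C)O[C@H]3CC[C@@]24CO4)[C@@H]2[C@H](CC1=O)[C@]5(CO5)CCC2(C)C
F10 | step 17 | allylic alcohol from reduction of 30 at its carbonyl (mixture of carbinol epimers) | CC1=C(CC[C@H]2[C@]3(C)CC[C@H](O[Si](CC)(CC)CC)C(C)(C)O[C@H]3CC[C@]2(C)O)[C@@H]2[C@H](CC1O)[C@@](C)(O)CCC2(C)C
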